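**Plan**
Ring numbering used below: C1 carbonyl, C2=C3 alkene, C4 methoxy carbon, C5 methylene, C6 quaternary carbon; C7 is the benzylic carbon and C8 the methyl-bearing carbon of the side chain.
Retrosynthesis cuts, in order: the acetate and silyl ether; the C6–allyl bond; the ring bonds C4–C5 and C2=C3 (retro Michael addition/aldol condensation); the C7–C8 bond (retro-aldol).
Forward: the C7/C8 pair is made first by an auxiliary-controlled syn-aldol reaction, the acyl carbon is turned into a 1-acetylvinyl group, the cyclohexenone is closed in one operation, then allylation, desilylation and acetylation follow.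
Enabling feature: the γ-methoxy enone C1(=O)–C2=C3–C4(OMe)–C5H2–C6 is the Robinson-type retron of an α-methoxy aldehyde (C3, C4) and a vinyl ketone (C2, C1, C6, C5), so methoxyacetaldehyde delivers the ring at its final oxidation level.
Stereochemistry: C7 and C8 from the (R)-oxazolidinone auxiliary, C4 from the prolinol catalyst, C6 by substrate control (allylation anti to the C4 methoxy group, reinforced by allylic 1,3-strain at C8).

Key step: step 6

Remark: methoxyacetaldehyde is assumed to be used as the dry, freshly distilled monomer, and the facial sense in step 6 assumes the usual anti E enamine.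

**Step 1**
Reactants: 1 (4R)-4-benzyl-3-propanoyl-1,3-oxazolidin-2-one; 2 3,4,5-trimethoxybenzaldehyde
Product: 4 (4R)-4-benzyl-3-[(2R,3R)-3-hydroxy-2-methyl-3-(3,4,5-trimethoxyphenyl)propanoyl]-1,3-oxazolidin-2-one, via Z dibutylboron enolate 3 (not isolated)
Conditions: Bu2BOTf, iPr2NEt, CH2Cl2, 0 °C; then 2, −78 → 0 °C; then pH 7 phosphate buffer, MeOH, 30% H2O2, 0 °C
Reagents that add atoms: none
Why: Evans syn-aldol reaction: the Z boron enolate 3 reacts with 2 through a closed chair transition state on the enolate face remote from the benzyl group of the (R)-auxiliary, which should set the (2R,3R) syn pair that becomes C8 and C7 of the target.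

**Step 2**
Reactants: 4 (4R)-4-benzyl-3-[(2R,3R)-3-hydroxy-2-methyl-3-(3,4,5-trimethoxyphenyl)propanoyl]-1,3-oxazolidin-2-one
Product: 5 (2R,3R)-3-hydroxy-N-methoxy-N,2-dimethyl-3-(3,4,5-trimethoxyphenyl)propanamide
Conditions: MeONHMe·HCl, AlMe3, CH2Cl2, −15 → 0 °C; then aq. KNaC4H4O6
Reagents that add atoms: N,O-dimethylhydroxylamine hydrochloride, CNOC.Cl
Why: Aluminium amide aminolysis of the imide (transamination), assisted by the aluminium alkoxide of the free β-hydroxyl, should release the auxiliary and give the N-methoxy-N-methylamide without retro-aldol cleavage or epimerisation.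

**Step 3**
Reactants: 5 (2R,3R)-3-hydroxy-N-methoxy-N,2-dimethyl-3-(3,4,5-trimethoxyphenyl)propanamide
Product: 6 (2R,3R)-3-(tert-butyldimethylsilyloxy)-N-methoxy-N,2-dimethyl-3-(3,4,5-trimethoxyphenyl)propanamide
Conditions: TBSOTf, 2,6-lutidine, CH2Cl2, 0 °C
Reagents that add atoms: tert-butyldimethylsilyl trifluoromethanesulfonate, CC(C)(C)[Si](C)(C)OS(=O)(=O)C(F)(F)F
Why: Silyl triflate silylation of the secondary benzylic alcohol masks it against the organolithium and amide bases to come and prevents its conjugate addition to the vinyl ketone of 9.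

**Step 4**
Reactants: 6 (2R,3R)-3-(tert-butyldimethylsilyloxy)-N-methoxy-N,2-dimethyl-3-(3,4,5-trimethoxyphenyl)propanamide
Product: 7 (4R,5R)-5-(tert-butyldimethylsilyloxy)-2-ethoxy-4-methyl-5-(3,4,5-trimethoxyphenyl)pent-1-en-3-one
Conditions: ethyl vinyl ether, t-BuLi, THF, −78 → 0 °C; then 6, −78 °C; aq. NH4Cl
Reagents that add atoms: ethyl vinyl ether (as its 1-lithio derivative), C=COCC
Why: Acylation of an α-alkoxyvinyllithium by an N-methoxy-N-methylamide stops at the ketone because the chelated tetrahedral adduct collapses only on work-up, and the cold, non-equilibrating conditions should leave the α-stereocentre intact.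

**Step 5**
Reactants: 7 (4R,5R)-5-(tert-butyldimethylsilyloxy)-2-ethoxy-4-methyl-5-(3,4,5-trimethoxyphenyl)pent-1-en-3-one
Product: 9 (4S,5R)-5-(tert-butyldimethylsilyloxy)-4-methyl-3-methylidene-5-(3,4,5-trimethoxyphenyl)pentan-2-one, via 2-ethoxydiene 8 (not isolated)
Conditions: Cp2TiMe2, toluene, 65 °C, dark; then 0.5 M aq. oxalic acid, THF, 0 °C
Reagents that add atoms: dimethyltitanocene Cp2TiMe2, C[Ti](C)(C1C=CC=C1)C1C=CC=C1; water, O
Why: Petasis methylenation with the non-basic titanium methylidene should convert the epimerisable β-silyloxy ketone into the 2-ethoxy-1,3-diene 8 without epimerisation or β-elimination, and mild acid then hydrolyses the enol ether by protonation at its CH2 terminus to unmask the acetyl group next to the retained 1,1-disubstituted alkene.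

**Step 6**
Reactants: 9 (4S,5R)-5-(tert-butyldimethylsilyloxy)-4-methyl-3-methylidene-5-(3,4,5-trimethoxyphenyl)pentan-2-one; 10 methoxyacetaldehyde
Product: 12 (4R)-6-[(1R,2S)-1-(tert-butyldimethylsilyloxy)-1-(3,4,5-trimethoxyphenyl)propan-2-yl]-4-methoxycyclohex-2-en-1-one (both C6 epimers), via keto aldehyde 11 (not isolated)
Conditions: (S)-α,α-diphenylprolinol trimethylsilyl ether (20 mol %), 4-nitrophenol (20 mol %), CHCl3, 4 °C → rt; remove excess 10 in vacuo; then LiOH·H2O (20 mol %), i-PrOH, 0 °C
Reagents that add atoms: none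
Why: The amine catalyst condenses with aldehyde 10 to the anti E enamine, whose methoxy-bearing carbon adds to the terminal CH2 of vinyl ketone 9 (new C4–C5 bond), hydrolysis gives keto aldehyde 11, and on addition of LiOH the methyl ketone enolate attacks the aldehyde and the aldol loses water (new C2=C3 bond). The closest known reaction type is the amine-catalysed Michael addition of aldehydes to vinyl ketones followed by aldol condensation, a Robinson-type annulation to 4-substituted cyclohex-2-enones, with α-alkoxy aldehydes being established enamine donors. The one ring closes by a 6-(enolendo)-exo-trig aldol addition. The new C4 stereocentre is controlled by the catalyst, whose diphenyl(silyloxy)methyl group blocks one enamine face so that the (S)-catalyst should deliver the (R)-configured methoxy carbon, whereas C6 is formed without control and is planarised again in step 7. The step needs chemoselectivity (only 10 can form an enamine and only the acetyl CH3 can reach the aldehyde through a six-membered transition state, the alternatives being four-membered rings) and retention of the C4 configuration, which should hold because cyclisation–dehydration is irreversible and the α-methoxy aldehyde should be consumed faster than it enolises under catalytic LiOH at 0 °C.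

**Step 7**
Reactants: 12 (4R)-6-[(1R,2S)-1-(tert-butyldimethylsilyloxy)-1-(3,4,5-trimethoxyphenyl)propan-2-yl]-4-methoxycyclohex-2-en-1-one
Product: 14 (4R,6R)-6-[(1R,2S)-1-(tert-butyldimethylsilyloxy)-1-(3,4,5-trimethoxyphenyl)propan-2-yl]-4-methoxy-6-(prop-2-en-1-yl)cyclohex-2-en-1-one, via lithium dienolate 13 (not isolated)
Conditions: LiN(iPr)2, THF, −78 °C; then allyl bromide, DMPU, −78 → −30 °C
Reagents that add atoms: allyl bromide, C=CCBr
Why: Enolate alkylation: kinetic deprotonation at the only α'-hydrogen gives the cross-conjugated dienolate 13, which should be allylated anti to the pseudoaxial C4 methoxy group, the face also left open by allylic 1,3-strain at C8 (C8–H in the enolate plane toward O–Li, silyloxybenzyl group on the methoxy face), so that the quaternary centre forms as 6R with allyl trans to methoxy.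

**Step 8**
Reactants: 14 (4R,6R)-6-[(1R,2S)-1-(tert-butyldimethylsilyloxy)-1-(3,4,5-trimethoxyphenyl)propan-2-yl]-4-methoxy-6-(prop-2-en-1-yl)cyclohex-2-en-1-one
Product: 15 megaphone, (4R,6R)-6-[(1R,2S)-1-hydroxy-1-(3,4,5-trimethoxyphenyl)propan-2-yl]-4-methoxy-6-(prop-2-en-1-yl)cyclohex-2-en-1-one
Conditions: HF·pyridine, pyridine, THF, 0 °C → rt
Reagents that add atoms: none
Why: Fluoride-induced cleavage of the Si–O bond under buffered, weakly acidic conditions should free the benzylic alcohol without touching the γ-methoxy enone, the allyl group or the aryl methyl ethers.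

**Step 9**
Reactants: 15 megaphone
Product: 16 megaphone acetate, (1R,2S)-2-[(1R,5R)-5-methoxy-2-oxo-1-(prop-2-en-1-yl)cyclohex-3-en-1-yl]-1-(3,4,5-trimethoxyphenyl)propyl acetate
Conditions: Ac2O, pyridine, DMAP (cat.), CH2Cl2, rt
Reagents that add atoms: acetic anhydride, CC(=O)OC(C)=O
Why: DMAP-catalysed acylation of the secondary benzylic alcohol with the anhydride gives the acetate and involves none of the stereocentres.

**Compound list**
1 | (4R)-4-benzyl-3-propanoyl-1,3-oxazolidin-2-one | CCC(=O)N1[C@H](Cc2ccccc2)COC1=O | starting material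
2 | 3,4,5-trimethoxybenzaldehyde | COc1cc(C=O)cc(OC)c1OC | starting material
3 | Z dibutylboron enolate of 1 | C/C=C(\OB(CCCC)CCCC)N1[C@H](Cc2ccccc2)COC1=O | intermediate (not isolated)
4 | (4R)-4-benzyl-3-[(2R,3R)-3-hydroxy-2-methyl-3-(3,4,5-trimethoxyphenyl)propanoyl]-1,3-oxazolidin-2-one | O=C(N1[C@H](Cc2ccccc2)COC1=O)[C@H](C)[C@@H](O)c1cc(OC)c(OC)c(OC)c1 | intermediate
5 | (2R,3R)-3-hydroxy-N-methoxy-N,2-dimethyl-3-(3,4,5-trimethoxyphenyl)propanamide | CON(C)C(=O)[C@H](C)[C@@H](O)c1cc(OC)c(OC)c(OC)c1 | intermediate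
6 | (2R,3R)-3-(tert-butyldimethylsilyloxy)-N-methoxy-N,2-dimethyl-3-(3,4,5-trimethoxyphenyl)propanamide | CON(C)C(=O)[C@H](C)[C@@H](O[Si](C)(C)C(C)(C)C)c1cc(OC)c(OC)c(OC)c1 | intermediate
7 | (4R,5R)-5-(tert-butyldimethylsilyloxy)-2-ethoxy-4-methyl-5-(3,4,5-trimethoxyphenyl)pent-1-en-3-one | CCOC(=C)C(=O)[C@H](C)[C@@H](O[Si](C)(C)C(C)(C)C)c1cc(OC)c(OC)c(OC)c1 | intermediate
8 | tert-butyl{[(1R,2S)-4-ethoxy-2-methyl-3-methylidene-1-(3,4,5-trimethoxyphenyl)pent-4-en-1-yl]oxy}dimethylsilane | CCOC(=C)C(=C)[C@H](C)[C@@H](O[Si](C)(C)C(C)(C)C)c1cc(OC)c(OC)c(OC)c1 | intermediate (not isolated)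
9 | (4S,5R)-5-(tert-butyldimethylsilyloxy)-4-methyl-3-methylidene-5-(3,4,5-trimethoxyphenyl)pentan-2-one | CC(=O)C(=C)[C@H](C)[C@@H](O[Si](C)(C)C(C)(C)C)c1cc(OC)c(OC)c(OC)c1 | intermediate
10 | methoxyacetaldehyde | COCC=O | starting material
11 | (2R,5S,6R)-4-acetyl-6-(tert-butyldimethylsilyloxy)-2-methoxy-5-methyl-6-(3,4,5-trimethoxyphenyl)hexanal (C4 epimers) | O=C[C@H](OC)CC(C(C)=O)[C@H](C)[C@@H](O[Si](C)(C)C(C)(C)C)c1cc(OC)c(OC)c(OC)c1 | intermediate (not isolated)
12 | (4R)-6-[(1R,2S)-1-(tert-butyldimethylsilyloxy)-1-(3,4,5-trimethoxyphenyl)propan-2-yl]-4-methoxycyclohex-2-en-1-one (C6 epimers) | CO[C@H]1C=CC(=O)C(C1)[C@H](C)[C@@H](O[Si](C)(C)C(C)(C)C)c1cc(OC)c(OC)c(OC)c1 | intermediate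
13 | lithium (4R)-2-[(1R,2S)-1-(tert-butyldimethylsilyloxy)-1-(3,4,5-trimethoxyphenyl)propan-2-yl]-4-methoxycyclohexa-1,5-dien-1-olate | [Li]OC1=C([C@H](C)[C@@H](O[Si](C)(C)C(C)(C)C)c2cc(OC)c(OC)c(OC)c2)C[C@@H](OC)C=C1 | intermediate (not isolated)
14 | (4R,6R)-6-[(1R,2S)-1-(tert-butyldimethylsilyloxy)-1-(3,4,5-trimethoxyphenyl)propan-2-yl]-4-methoxy-6-(prop-2-en-1-yl)cyclohex-2-en-1-one | C=CC[C@]1([C@H](C)[C@@H](O[Si](C)(C)C(C)(C)C)c2cc(OC)c(OC)c(OC)c2)C[C@@H](OC)C=CC1=O | intermediate
15 | megaphone, (4R,6R)-6-[(1R,2S)-1-hydroxy-1-(3,4,5-trimethoxyphenyl)propan-2-yl]-4-methoxy-6-(prop-2-en-1-yl)cyclohex-2-en-1-one | C=CC[C@]1([C@H](C)[C@@H](O)c2cc(OC)c(OC)c(OC)c2)C[C@@H](OC)C=CC1=O | intermediate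
16 | megaphone acetate, (1R,2S)-2-[(1R,5R)-5-methoxy-2-oxo-1-(prop-2-en-1-yl)cyclohex-3-en-1-yl]-1-(3,4,5-trimethoxyphenyl)propyl acetate | C=CC[C@]1([C@H](C)[C@@H](OC(C)=O)c2cc(OC)c(OC)c(OC)c2)C[C@@H](OC)C=CC1=O | target

**Step count and risks**
Total step count: 9. Longest linear sequence: 9 steps (1 and 2 to 16).

Steps most likely to fail:

1. Step 6. The conjugate addition may be sluggish because the vinyl ketone is α-branched, and the C4 configuration may erode through enolisation of the α-methoxy aldehyde before ring closure. The fallback sets out from 9 and 10 and comes back to the route at 12. It gives up catalyst control and uses a stoichiometric, unhindered enamine. Aldehyde 10 is condensed with pyrrolidine (K2CO3, Et2O) to the enamine 1-[(E)-2-methoxyethenyl]pyrrolidine F1. A Stork enamine Michael addition of F1 to 9 in MeCN, followed by hydrolysis with aqueous AcOH/NaOAc, should give 11 together with its C2 epimer, (2S,5S,6R)-4-acetyl-6-(tert-butyldimethylsilyloxy)-2-methoxy-5-methyl-6-(3,4,5-trimethoxyphenyl)hexanal F2. Cyclisation of the mixture with catalytic LiOH in i-PrOH should give 12 and the (4S)-epimer of 12 F3, which are diastereomers because of C7 and C8 and would be separated by chromatography.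

2. Step 7. γ-Deprotonation may compete, alkylation of the hindered tetrasubstituted enolate may be slow, and facial selectivity may be insufficient. The fallback sets out from 12 and comes back at 14. It replaces the lithium enolate alkylation by a Tsuji allylation of a defined enol silane. Soft enolisation of 12 (Et3SiOTf, Et3N, CH2Cl2, −78 → 0 °C) should give the cross-conjugated triethylsilyl dienol ether of 12 F4. F4 is then treated with diallyl carbonate, Pd2(dba)3 (zerovalent palladium), a tert-butyl phosphinooxazoline ligand whose enantiomer is chosen to reinforce the substrate bias, and Bu4N[Ph3SiF2] in THF at 25 °C. The π-allyl electrophile is more reactive toward hindered enolates and adds ligand control to the facial selectivity.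

3. Step 5. Methylenation of the hindered cross-conjugated ketone may be incomplete, or prolonged heating may cause epimerisation at the α-carbon or loss of the silyloxy group by β-elimination. The fallback sets out from 6 and comes back at 8 (and from there at 9 by the same hydrolysis). It builds the diene by cross-coupling instead of carbonyl olefination. Amide 6 with MeMgBr (THF, 0 °C) should give (3R,4R)-4-(tert-butyldimethylsilyloxy)-3-methyl-4-(3,4,5-trimethoxyphenyl)butan-2-one F5. Kinetic enolisation at the methyl group (KN(SiMe3)2, PhNTf2, THF, −78 °C) should give (3R,4R)-4-(tert-butyldimethylsilyloxy)-3-methyl-4-(3,4,5-trimethoxyphenyl)but-1-en-2-yl trifluoromethanesulfonate F6. Stille coupling of F6 with tributyl(1-ethoxyvinyl)stannane (Pd(PPh3)4, LiCl, CuCl, THF, 60 °C) should give 8.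

**Further compounds**
F1 | step 6 | 1-[(E)-2-methoxyethenyl]pyrrolidine | CO/C=C/N1CCCC1
F2 | step 6 | (2S,5S,6R)-4-acetyl-6-(tert-butyldimethylsilyloxy)-2-methoxy-5-methyl-6-(3,4,5-trimethoxyphenyl)hexanal (C4 epimers) | O=C[C@@H](OC)CC(C(C)=O)[C@H](C)[C@@H](O[Si](C)(C)C(C)(C)C)c1cc(OC)c(OC)c(OC)c1
F3 | step 6 | (4S)-6-[(1R,2S)-1-(tert-butyldimethylsilyloxy)-1-(3,4,5-trimethoxyphenyl)propan-2-yl]-4-methoxycyclohex-2-en-1-one (C6 epimers) | CO[C@@H]1C=CC(=O)C(C1)[C@H](C)[C@@H](O[Si](C)(C)C(C)(C)C)c1cc(OC)c(OC)c(OC)c1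
F4 | step 7 | tert-butyl{[(1R,2S)-2-[(5R)-5-methoxy-2-(triethylsilyloxy)cyclohexa-1,3-dien-1-yl]-1-(3,4,5-trimethoxyphenyl)propyl]oxy}dimethylsilane | CC[Si](CC)(CC)OC1=C([C@H](C)[C@@H](O[Si](C)(C)C(C)(C)C)c2cc(OC)c(OC)c(OC)c2)C[C@@H](OC)C=C1
F5 | step 5 | (3R,4R)-4-(tert-butyldimethylsilyloxy)-3-methyl-4-(3,4,5-trimethoxyphenyl)butan-2-one | CC(=O)[C@H](C)[C@@H](O[Si](C)(C)C(C)(C)C)c1cc(OC)c(OC)c(OC)c1
F6 | step 5 | (3R,4R)-4-(tert-butyldimethylsilyloxy)-3-methyl-4-(3,4,5-trimethoxyphenyl)but-1-en-2-yl trifluoromethanesulfonate | C=C(OS(=O)(=O)C(F)(F)F)[C@H](C)[C@@H](O[Si](C)(C)C(C)(C)C)c1cc(OC)c(OC)c(OC)c1
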